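**Retrosynthetic overview** (locants: C1 lactone C=O, C2 lactone CH2, C3 CH–OO, C4 C(CH3)–O, C5 ring CH2, C6 C(CH3)–OO, C7–C16 chain)
1. Target 19 ⇐ alkene 18 (diimide) ⇐ allyl bicycle 13 + alkenyl phenol 17 (cross-metathesis): the C7–C16 chain is hung on an allyl group at C6.
2. 13 ⇐ 9: the C6 quaternary centre comes from allylation of a bicyclic peroxycarbenium ion (C6–C7 bond), followed by loss of an activating ester on C2.
3. 9 ⇐ acyclic hydroperoxy ketal 6 in one base-triggered cascade; ring order: 1,2-dioxane first (O–C3 bond), γ-lactone second (C2–C1 bond).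
4. Enabling feature: the peroxide oxygen on C3 is β to the lactone carbonyl C1. Adding that oxygen to a C2=C3 enoate therefore makes C2 a carbanion three atoms from the C4 oxygen, which already carries C1 as a carbonate (5-exo); the 1,3 relation of C4–O and C6–OO makes the dioxane closure 6-exo.
5. 6 ⇐ (S)-2-methylglycidol (C4 stereocentre) + isopropenyl Grignard (C5, C6) + Wittig ylide (C2 and its activating ester) + ClCO2Me (C1) + O3/MeOH (peroxide).

Key step: step 5

Remark: (S)-2-methylglycidol is assumed to be purchasable in high enantiomeric purity (otherwise it is the Sharpless asymmetric epoxidation product of 2-methylprop-2-en-1-ol, one extra step); 6 to 9 are carried as mixtures at the ketal carbon C6, which step 6 erases.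

**Step 1**
Reactants: 1 (2S)-(2-methyloxiran-2-yl)methanol
Product: 2 (2R)-2,4-dimethylpent-4-ene-1,2-diol
Conditions: CH2=C(CH3)MgBr (3 equiv), CuI (10 mol %), THF, −40 → 0 °C; aq NH4Cl
Reagents that add atoms: isopropenylmagnesium bromide, CC(=C)[Mg]Br
Why: Copper-catalysed Grignard opening of the 2,2-disubstituted epoxide at its CH2 terminus (SN2); the quaternary carbinol carbon (future C4) is not a reaction centre, so the configuration of 1 is carried into 2 (the descriptor changes from S to R only because the CIP priorities change).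

**Step 2**
Reactants: 2 (2R)-2,4-dimethylpent-4-ene-1,2-diol
Product: 4 tert-butyl (2E,4R)-4-hydroxy-4,6-dimethylhepta-2,6-dienoate, via hydroxy aldehyde 3 (not isolated)
Conditions: IBX (1.5 equiv), DMSO, 23 °C; then Ph3P=CHCO2tBu (1.3 equiv), 23 °C
Reagents that add atoms: tert-butyl (triphenylphosphoranylidene)acetate, CC(C)(C)OC(=O)C=P(c1ccccc1)(c1ccccc1)c1ccccc1
Why: IBX oxidation of the primary hydroxyl of the 1,2-diol (no glycol cleavage) followed in the same pot by a Wittig reaction with a stabilised ylide, which should give the E-enoate; C4 bears no hydrogen and cannot epimerise.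

**Step 3**
Reactants: 4 tert-butyl (2E,4R)-4-hydroxy-4,6-dimethylhepta-2,6-dienoate
Product: 5 tert-butyl (2E,4R)-4-[(methoxycarbonyl)oxy]-4,6-dimethylhepta-2,6-dienoate
Conditions: LiN(SiMe3)2 (1.1 equiv), THF, −78 °C; ClCO2Me (1.3 equiv), −78 → 0 °C
Reagents that add atoms: methyl chloroformate, COC(=O)Cl
Why: O-Acylation of the lithium tert-alkoxide with a chloroformate; this places the future lactone carbonyl C1 on the C4 oxygen.

**Step 4**
Reactants: 5 tert-butyl (2E,4R)-4-[(methoxycarbonyl)oxy]-4,6-dimethylhepta-2,6-dienoate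
Product: 6 tert-butyl (2E,4R)-6-hydroperoxy-6-methoxy-4-[(methoxycarbonyl)oxy]-4-methylhept-2-enoate (both C6 epimers)
Conditions: O3 (1 equiv, Sudan Red 7B end point), CH2Cl2/MeOH 4:1, −78 °C; N2 purge, 23 °C
Reagents that add atoms: ozone, [O-][O+]=O; methanol, CO
Why: Criegee ozonolysis in methanol: the electron-rich 1,1-disubstituted alkene should be cleaved much faster than the enoate, and the more substituted carbonyl oxide is trapped by MeOH as the α-methoxy hydroperoxide; the new ketal centre C6 forms without control and is erased in step 6.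

**Step 5 (key step)**
Reactants: 6 tert-butyl (2E,4R)-6-hydroperoxy-6-methoxy-4-[(methoxycarbonyl)oxy]-4-methylhept-2-enoate
Product: 9 tert-butyl (4aR,7aR)-3-methoxy-3,4a-dimethyl-6-oxohexahydrofuro[3,2-c][1,2]dioxine-7-carboxylate, via lithium peroxide 7 (not isolated), via dioxane ester enolate 8 (not isolated)
Conditions: LiN(SiMe3)2 (2.2 equiv), THF, −78 → −30 °C; AcOH (3 equiv), −78 °C
Reagents that add atoms: none
Why: Proposed new method: LiN(SiMe3)2 deprotonates the hydroperoxy ketal to 7, whose peroxide oxygen adds to C3 of the enoate (oxa-Michael), and the C2 tert-butyl ester enolate 8 formed in this way attacks the carbonate carbonyl C1 held on the C4 oxygen (Claisen/Dieckmann-type acyl substitution with loss of methoxide), so that the C2–C1 bond closes the lactone; the methoxide released stores the product as its stabilised β-dicarbonyl enolate until the cold AcOH quench. The closest known reaction types are the intramolecular peroxy-Michael addition of hydroperoxy ketals to enoates (the standard entry to 3-methoxy-1,2-dioxanes) and hetero-Michael/Dieckmann annulations (glycolate or thioglycolate plus acrylate); new is their combination with a carbonate as acyl acceptor on a peroxide. Ring closures: the 1,2-dioxane by 6-exo-trig attack of O on C3, then the γ-lactone by 5-exo-trig attack of C2 on C1. C3 should be set in a chair-like Michael transition state with the enoate arm equatorial and, at C4, methyl equatorial and the carbonate oxygen axial, which places C2 cis to the C4 oxygen (3R, cis ring fusion) and is backed by the reversibility of the addition; C4 is untouched, and C6 and C2 remain mixtures that steps 6 and 7 erase. The step needs C-acylation of enolate 8 to outrun its 3-exo attack on the O–O bond (epoxide formation) and needs the peroxide anion to add to the enoate and not to the carbonate: the first should be secured by the five-membered, gem-disubstituent-assisted acyl transfer being fast at −78 °C and by the cold quench, the second by the hindered, unactivated methyl carbonate on a tertiary oxygen, which the peroxide could reach only through a seven-membered transition state.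

**Step 6**
Reactants: 9 tert-butyl (4aR,7aR)-3-methoxy-3,4a-dimethyl-6-oxohexahydrofuro[3,2-c][1,2]dioxine-7-carboxylate
Product: 11 tert-butyl (3S,4aR,7aR)-3,4a-dimethyl-6-oxo-3-(prop-2-en-1-yl)hexahydrofuro[3,2-c][1,2]dioxine-7-carboxylate, via peroxycarbenium ion 10 (not isolated)
Conditions: CH2=CHCH2SiMe3 (3 equiv), Me3SiOSO2CF3 (0.3 equiv), CH2Cl2, −78 °C
Reagents that add atoms: allyltrimethylsilane, C=CC[Si](C)(C)C
Why: Hosomi–Sakurai-type allylation of the cyclic peroxycarbenium ion 10 formed by ionisation of the ketal methoxy group (known for 3-alkoxy-1,2-dioxolanes and 3-alkoxy-1,2-dioxanes); the allylsilane should attack C6 axially through a chair-like transition state on the face syn to the pseudoaxial C4 oxygen and anti to the C4 methyl group, which puts the allyl group cis to the lactone oxygen and the C6 methyl cis to the C4 methyl (6S in the locants of the overview).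

**Step 7**
Reactants: 11 tert-butyl (3S,4aR,7aR)-3,4a-dimethyl-6-oxo-3-(prop-2-en-1-yl)hexahydrofuro[3,2-c][1,2]dioxine-7-carboxylate
Product: 13 (3S,4aR,7aR)-3,4a-dimethyl-3-(prop-2-en-1-yl)-3,4,4a,7a-tetrahydrofuro[3,2-c][1,2]dioxin-6(7H)-one, via carboxylic acid 12 (not isolated)
Conditions: CF3CO2H/CH2Cl2 1:4, 0 → 23 °C; concentrate; toluene, 90 °C
Reagents that add atoms: none
Why: Acidolysis of the tert-butyl ester (loss of isobutene) and thermal decarboxylation of the malonic-type α-carboxy lactone through the cyclic six-membered transition state, under base-free conditions that should spare the β-peroxy lactone; C2 ceases to be a stereocentre.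

**Step 8**
Reactants: 14 nona-1,8-diene; 15 4-iodophenol
Product: 17 4-(non-8-en-1-yl)phenol, via alkylborane 16 (not isolated)
Conditions: 14 (3 equiv), 9-BBN-H (1 equiv), THF, 0 → 23 °C; excess 14 removed in vacuo; 15 (0.8 equiv), PdCl2(dppf) (3 mol %), K3PO4 (3 equiv), DMF/H2O, 60 °C
Reagents that add atoms: none
Why: Anti-Markovnikov hydroboration of one terminal alkene of the diene used in excess, then B-alkyl Suzuki–Miyaura coupling with the aryl iodide; no stereocentre is formed.

**Step 9**
Reactants: 13 (3S,4aR,7aR)-3,4a-dimethyl-3-(prop-2-en-1-yl)-3,4,4a,7a-tetrahydrofuro[3,2-c][1,2]dioxin-6(7H)-one; 17 4-(non-8-en-1-yl)phenol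
Product: 18 (3S,4aR,7aR)-3-[10-(4-hydroxyphenyl)dec-2-en-1-yl]-3,4a-dimethyl-3,4,4a,7a-tetrahydrofuro[3,2-c][1,2]dioxin-6(7H)-one (E/Z mixture)
Conditions: 17 (3 equiv), second-generation Grubbs catalyst RuCl2(H2IMes)(PCy3)(=CHPh) (5 mol %), CH2Cl2, 40 °C
Reagents that add atoms: none
Why: Olefin cross-metathesis between the hindered, slowly homodimerising allyl group of 13 and an excess of the unhindered terminal alkene 17; dialkyl peroxides and free phenols are expected to be tolerated by the ruthenium alkylidene, and the alkene geometry is irrelevant.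

**Step 10**
Reactants: 18 (3S,4aR,7aR)-3-[10-(4-hydroxyphenyl)dec-2-en-1-yl]-3,4a-dimethyl-3,4,4a,7a-tetrahydrofuro[3,2-c][1,2]dioxin-6(7H)-one
Product: 19 plakortolide S, (3S,4aR,7aR)-3-[10-(4-hydroxyphenyl)decyl]-3,4a-dimethyl-3,4,4a,7a-tetrahydrofuro[3,2-c][1,2]dioxin-6(7H)-one
Conditions: KO2CN=NCO2K (10 equiv), AcOH (20 equiv), MeOH/CH2Cl2, 0 → 23 °C
Reagents that add atoms: none
Why: Diimide reduction (syn transfer of H2 from HN=NH generated from the azodicarboxylate) should saturate the disubstituted alkene without touching the O–O bond, which catalytic hydrogenation would cleave; no stereocentre is affected.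

**Compound list**
1 | (2S)-(2-methyloxiran-2-yl)methanol, (S)-2-methylglycidol | C[C@]1(CO)CO1 | starting material
2 | (2R)-2,4-dimethylpent-4-ene-1,2-diol | C[C@](O)(CO)CC(C)=C | intermediate
3 | (2R)-2-hydroxy-2,4-dimethylpent-4-enal | C[C@](O)(C=O)CC(C)=C | intermediate (not isolated)
4 | tert-butyl (2E,4R)-4-hydroxy-4,6-dimethylhepta-2,6-dienoate | C[C@](O)(/C=C/C(=O)OC(C)(C)C)CC(C)=C | intermediate
5 | tert-butyl (2E,4R)-4-[(methoxycarbonyl)oxy]-4,6-dimethylhepta-2,6-dienoate | C[C@](OC(=O)OC)(/C=C/C(=O)OC(C)(C)C)CC(C)=C | intermediate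
6 | tert-butyl (2E,4R)-6-hydroperoxy-6-methoxy-4-[(methoxycarbonyl)oxy]-4-methylhept-2-enoate (both C6 epimers) | C[C@](OC(=O)OC)(/C=C/C(=O)OC(C)(C)C)CC(C)(OC)OO | intermediate
7 | lithium peroxide of 6 | C[C@](OC(=O)OC)(/C=C/C(=O)OC(C)(C)C)CC(C)(OC)O[O-].[Li+] | intermediate (not isolated)
8 | lithium enolate of tert-butyl 2-[(3R,4R)-6-methoxy-4-[(methoxycarbonyl)oxy]-4,6-dimethyl-1,2-dioxan-3-yl]acetate | COC1(C)C[C@@](C)(OC(=O)OC)[C@@H](C=C([O-])OC(C)(C)C)OO1.[Li+] | intermediate (not isolated)
9 | tert-butyl (4aR,7aR)-3-methoxy-3,4a-dimethyl-6-oxohexahydrofuro[3,2-c][1,2]dioxine-7-carboxylate (mixture at the ketal carbon and at the ester-bearing carbon) | COC1(C)C[C@@]2(C)OC(=O)C(C(=O)OC(C)(C)C)[C@H]2OO1 | intermediate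
10 | bicyclic peroxycarbenium triflate derived from 9 | CC1=[O+]O[C@@H]2C(C(=O)OC(C)(C)C)C(=O)O[C@]2(C)C1.[O-]S(=O)(=O)C(F)(F)F | intermediate (not isolated)
11 | tert-butyl (3S,4aR,7aR)-3,4a-dimethyl-6-oxo-3-(prop-2-en-1-yl)hexahydrofuro[3,2-c][1,2]dioxine-7-carboxylate | C[C@]1(CC=C)C[C@@]2(C)OC(=O)C(C(=O)OC(C)(C)C)[C@H]2OO1 | intermediate
12 | (3S,4aR,7aR)-3,4a-dimethyl-6-oxo-3-(prop-2-en-1-yl)hexahydrofuro[3,2-c][1,2]dioxine-7-carboxylic acid | C[C@]1(CC=C)C[C@@]2(C)OC(=O)C(C(=O)O)[C@H]2OO1 | intermediate (not isolated)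
13 | (3S,4aR,7aR)-3,4a-dimethyl-3-(prop-2-en-1-yl)-3,4,4a,7a-tetrahydrofuro[3,2-c][1,2]dioxin-6(7H)-one | C[C@]1(CC=C)C[C@@]2(C)OC(=O)C[C@H]2OO1 | intermediate
14 | nona-1,8-diene | C=CCCCCCC=C | starting material
15 | 4-iodophenol | Oc1ccc(I)cc1 | starting material
16 | 9-(non-8-en-1-yl)-9-borabicyclo[3.3.1]nonane | C=CCCCCCCCB1C2CCCC1CCC2 | intermediate (not isolated)
17 | 4-(non-8-en-1-yl)phenol | C=CCCCCCCCc1ccc(O)cc1 | intermediate
18 | (3S,4aR,7aR)-3-[10-(4-hydroxyphenyl)dec-2-en-1-yl]-3,4a-dimethyl-3,4,4a,7a-tetrahydrofuro[3,2-c][1,2]dioxin-6(7H)-one (E/Z mixture) | C[C@]1(CC=CCCCCCCCc3ccc(O)cc3)C[C@@]2(C)OC(=O)C[C@H]2OO1 | intermediate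
19 | plakortolide S, (3S,4aR,7aR)-3-[10-(4-hydroxyphenyl)decyl]-3,4a-dimethyl-3,4,4a,7a-tetrahydrofuro[3,2-c][1,2]dioxin-6(7H)-one | C[C@]1(CCCCCCCCCCc2ccc(O)cc2)C[C@@]2(C)OC(=O)C[C@H]2OO1 | target

**Step count**
Total: 10 steps. Longest linear sequence: 9 steps (1 → 19 through steps 1–7, 9 and 10); step 8 is a one-step side branch.

**Steps most likely to fail**

Step 5 (Proposed new method). What may go wrong: attack of the C2 enolate on the O–O bond (epoxide formation with opening of the dioxane) or attack of the peroxide anion on the carbonate instead of C-acylation, and incomplete facial control at C3. Fallback, from 6 back to 9: the two ring closures are separated into two reactions of known type. 6 would be cyclised under the standard protic conditions for peroxy-Michael additions of hydroperoxy ketals (Et2NH cat., CF3CH2OH, 23 °C), where the enolate is protonated at once and no carbonate-attacking strong base is present, to give the isolated monocyclic dioxane tert-butyl 2-[(3R,4R)-6-methoxy-4-[(methoxycarbonyl)oxy]-4,6-dimethyl-1,2-dioxan-3-yl]acetate F1. F1, which no longer holds a free peroxide anion, would then be enolised with LiN(SiMe3)2 in THF at −78 °C and should close to 9 by the ordinary intramolecular Claisen (Dieckmann-type) acylation of the ester enolate by the carbonate.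

Step 6. What may go wrong: ionisation by opening of the ring (loss of the ring peroxide oxygen instead of methoxide), or poor facial selectivity in the attack on the bicyclic cation. Fallback, from 6 back to 11: the C6–C7 bond is made on the acyclic ketal, before either ring exists and without reliance on the facial bias of the bicycle, at the price of an epimer separation. 6 would be silylated (Et3SiCl, imidazole, DMF) to tert-butyl (2E,4R)-6-methoxy-4-[(methoxycarbonyl)oxy]-4-methyl-6-[(triethylsilyl)peroxy]hept-2-enoate F2. F2 would be allylated at the ketal carbon (CH2=CHCH2SiMe3, TiCl4, CH2Cl2, −78 °C; peroxycarbenium allylation of an acyclic silyl peroxy ketal) to tert-butyl (2E,4R)-4-[(methoxycarbonyl)oxy]-4,6-dimethyl-6-[(triethylsilyl)peroxy]nona-2,8-dienoate F3 (both C6 epimers). F3 would be desilylated (HF·pyridine, THF, 0 °C) to tert-butyl (2E,4R)-6-hydroperoxy-4-[(methoxycarbonyl)oxy]-4,6-dimethylnona-2,8-dienoate F4. The conditions of step 5 should then convert F4 into 11 and its C6 epimer tert-butyl (3R,4aR,7aR)-3,4a-dimethyl-6-oxo-3-(prop-2-en-1-yl)hexahydrofuro[3,2-c][1,2]dioxine-7-carboxylate F5, which are separated by chromatography.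

Step 7. What may go wrong: acid-induced or thermal cleavage of the O–O bond, or retro-oxa-Michael opening of the dioxane, during ester acidolysis and decarboxylation. Fallback, from 2 back to 13 (it replaces steps 2–7): the lactone is made without any carboxyl group on C2, so nothing has to be removed in the presence of the peroxide; in this detour the lactone is closed at its acyl–oxygen bond. 2 would be oxidised as in step 2 to 3 and olefinated Z-selectively (ethyl 2-(diphenoxyphosphoryl)acetate, NaH, THF, −78 °C) to ethyl (2Z,4R)-4-hydroxy-4,6-dimethylhepta-2,6-dienoate F6. F6 lactonises (cat. TsOH or on standing) to (5R)-5-methyl-5-(2-methylprop-2-en-1-yl)furan-2(5H)-one F7. Ozonolysis of F7 in CH2Cl2/MeOH as in step 4 would give (5R)-5-(2-hydroperoxy-2-methoxypropyl)-5-methylfuran-2(5H)-one F8. Amine-mediated intramolecular peroxy-Michael addition of F8 to its butenolide (Et2NH cat., CF3CH2OH, 23 °C; cis ring fusion enforced by the tether) should give (4aR,7aR)-3-methoxy-3,4a-dimethyl-3,4,4a,7a-tetrahydrofuro[3,2-c][1,2]dioxin-6(7H)-one F9. Allylation of F9 under the conditions of step 6 would give 13.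

**Further compounds**
F1 | step 5 | tert-butyl 2-[(3R,4R)-6-methoxy-4-[(methoxycarbonyl)oxy]-4,6-dimethyl-1,2-dioxan-3-yl]acetate | COC1(C)C[C@@](C)(OC(=O)OC)[C@@H](CC(=O)OC(C)(C)C)OO1
F2 | step 6 | tert-butyl (2E,4R)-6-methoxy-4-[(methoxycarbonyl)oxy]-4-methyl-6-[(triethylsilyl)peroxy]hept-2-enoate | C[C@](OC(=O)OC)(/C=C/C(=O)OC(C)(C)C)CC(C)(OC)OO[Si](CC)(CC)CC
F3 | step 6 | tert-butyl (2E,4R)-4-[(methoxycarbonyl)oxy]-4,6-dimethyl-6-[(triethylsilyl)peroxy]nona-2,8-dienoate | C[C@](OC(=O)OC)(/C=C/C(=O)OC(C)(C)C)CC(C)(CC=C)OO[Si](CC)(CC)CC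
F4 | step 6 | tert-butyl (2E,4R)-6-hydroperoxy-4-[(methoxycarbonyl)oxy]-4,6-dimethylnona-2,8-dienoate | C[C@](OC(=O)OC)(/C=C/C(=O)OC(C)(C)C)CC(C)(CC=C)OO
F5 | step 6 | tert-butyl (3R,4aR,7aR)-3,4a-dimethyl-6-oxo-3-(prop-2-en-1-yl)hexahydrofuro[3,2-c][1,2]dioxine-7-carboxylate | C[C@@]1(CC=C)C[C@@]2(C)OC(=O)C(C(=O)OC(C)(C)C)[C@H]2OO1
F6 | step 7 | ethyl (2Z,4R)-4-hydroxy-4,6-dimethylhepta-2,6-dienoate | C[C@](O)(/C=C\C(=O)OCC)CC(C)=C
F7 | step 7 | (5R)-5-methyl-5-(2-methylprop-2-en-1-yl)furan-2(5H)-one | C[C@]1(CC(C)=C)OC(=O)C=C1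
F8 | step 7 | (5R)-5-(2-hydroperoxy-2-methoxypropyl)-5-methylfuran-2(5H)-one | C[C@]1(CC(C)(OC)OO)OC(=O)C=C1
F9 | step 7 | (4aR,7aR)-3-methoxy-3,4a-dimethyl-3,4,4a,7a-tetrahydrofuro[3,2-c][1,2]dioxin-6(7H)-one | COC1(C)C[C@@]2(C)OC(=O)C[C@H]2OO1
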